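**Plan**
- Retrosynthetic cuts: the keto acid is treated as the hydrolysed form of a 3-alkylisocoumarin, so the carboxyl oxygen is first re-joined to C2' (lactone), and the C2 O-methyl and a chain acetate are restored.
- The isocoumarin is then cut in one operation at C6–C1' (arene–alkyne), C1–CO2 (arene–carboxyl) and O–C2' (lactone), leaving 3,5-dimethoxybenzyne, a C13 alkynyl acetate and CO2.
- Enabling feature: ring carbons C1 (carboxyl) and C6 (side chain) are neighbours next to the C2 oxygen, and the carboxyl carbon and the C2' ketone are 1,5-related. This is the pattern of an isocoumarin lactone ring built on the two carbons of an aryne.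
- Forward order: aryne precursor from 3,5-dimethoxyphenol (3 steps); alkyne from 11-bromoundecan-1-ol (2 steps); copper-catalysed three-component coupling that attaches the chain and closes the only new ring; peri-demethylation; hydrolytic ring opening.
- Stereochemistry: the target has no stereocentre and no stereogenic double bond, so nothing has to be set.

Key step: step 6

Assumption: the target is made and drawn as the open keto acid; in solution it may equilibrate with its cyclic lactol tautomer, which is the same compound for the purpose of this route.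

**Step 1**
Reactants: 1 3,5-dimethoxyphenol
Product: 2 3,5-dimethoxyphenyl isopropylcarbamate
Conditions: i-PrNCO, Et3N (cat.), CH2Cl2, rt
Reagents that add atoms: isopropyl isocyanate, CC(C)N=C=O
Why: Amine-catalysed addition of the phenol to the isocyanate (carbamoylation) should install an N-isopropyl carbamate that is a strong directing group for ortho-metalation and can later be removed under mild base.

**Step 2**
Reactants: 2 3,5-dimethoxyphenyl isopropylcarbamate
Product: 6 3,5-dimethoxy-2-(trimethylsilyl)phenyl isopropylcarbamate, via N-silylated carbamate 3 (not isolated), via ortho-lithiated N-silylated carbamate 4 (not isolated), via C-silylated N-silylated carbamate 5 (not isolated)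
Conditions: TBSOTf, TMEDA, Et2O, 0 °C → rt; n-BuLi, TMEDA, −78 °C; TMSCl, −78 °C → rt; aq. NaHSO4
Reagents that add atoms: chlorotrimethylsilane, C[Si](C)(C)Cl
Why: In a directed ortho-metalation, in situ N-silylation masks the N–H, n-BuLi/TMEDA should then remove the ring proton flanked by the carbamate oxygen and a methoxy group (two symmetry-equivalent sites, more activated than the position between the two methoxy groups), TMSCl traps the aryllithium and the N–Si bond is hydrolysed on acidic work-up.

**Step 3**
Reactants: 6 3,5-dimethoxy-2-(trimethylsilyl)phenyl isopropylcarbamate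
Product: 8 3,5-dimethoxy-2-(trimethylsilyl)phenyl trifluoromethanesulfonate, via 3,5-dimethoxy-2-(trimethylsilyl)phenol 7 (not isolated)
Conditions: DBU, Et2NH, MeCN, 40 °C; then PhNTf2, rt
Reagents that add atoms: N-phenylbis(trifluoromethanesulfonimide), O=S(=O)(N(c1ccccc1)S(=O)(=O)C(F)(F)F)C(F)(F)F
Why: DBU should induce E1cB loss of isopropyl isocyanate from the carbamate (scavenged by Et2NH as a urea), and the phenoxide is triflated in the same flask (O-sulfonylation), so the desilylation-prone silyl phenol need not be isolated.

**Step 4**
Reactants: 9 11-bromoundecan-1-ol; 10 lithium acetylide ethylenediamine complex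
Product: 11 tridec-12-yn-1-ol
Conditions: LiC≡CH·H2NCH2CH2NH2 (3 equiv), DMSO, 0 °C → rt; aq. NH4Cl
Reagents that add atoms: none
Why: SN2 alkylation of lithium acetylide by the primary bromide in DMSO should proceed with the hydroxyl carried as its lithium alkoxide, so no protection is needed when excess acetylide is used.

**Step 5**
Reactants: 11 tridec-12-yn-1-ol
Product: 12 tridec-12-yn-1-yl acetate
Conditions: Ac2O, pyridine, DMAP (cat.), CH2Cl2, 0 °C → rt
Reagents that add atoms: acetic anhydride, CC(=O)OC(C)=O
Why: DMAP-catalysed acylation gives an acetate that keeps the hydroxyl from adding to the aryne or being carboxylated in step 6 and should be stable to anhydrous CsF.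

**Step 6**
Reactants: 8 3,5-dimethoxy-2-(trimethylsilyl)phenyl trifluoromethanesulfonate; 12 tridec-12-yn-1-yl acetate; 13 carbon dioxide
Product: 16 11-(6,8-dimethoxy-1-oxo-1H-isochromen-3-yl)undecyl acetate, via 3,5-dimethoxybenzyne 14 (not isolated), via cesium 2-alkynylbenzoate 15 (not isolated)
Conditions: (IPr)CuCl [chloro(1,3-bis(2,6-diisopropylphenyl)imidazol-2-ylidene)copper, monovalent copper] (10 mol %), CsF (3 equiv), CO2 (1 atm), MeCN, 80 °C
Reagents that add atoms: none
Why: Fluoride attacks silicon in 8 and triflate leaves, releasing aryne 14, while the copper chloride complex and fluoride convert alkyne 12 into the carbene-ligated copper acetylide. The acetylide adds across the aryne (alkynylcupration) to give an ortho-alkynyl arylcopper, which inserts CO2 into its C–Cu bond to give carboxylate 15. The carboxylate oxygen then adds to the copper-activated triple bond in a 6-endo-dig closure that forms the lactone ring, and protonation of the resulting vinylcopper by a further molecule of alkyne returns the copper acetylide. The closest known reaction type is the copper-carbene-catalysed three-component coupling of arynes, terminal alkynes and CO2 to 3-substituted isocoumarins; no stereocentre is created. The step needs regioselective addition to the unsymmetrical aryne and 6-endo rather than 5-exo lactonisation. The methoxy group next to the aryne bond polarises it so that the acetylide bonds to the remote carbon (future C6) and copper, then CO2, to the carbon flanked by that methoxy group (future C1), while the bulky copper carboxylate on an alkyl-substituted alkyne should favour attack at the distal alkyne carbon.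

**Step 7**
Reactants: 16 11-(6,8-dimethoxy-1-oxo-1H-isochromen-3-yl)undecyl acetate
Product: 18 11-(8-hydroxy-6-methoxy-1-oxo-1H-isochromen-3-yl)undecyl acetate, via aryl dichloroborinate chelate 17 (not isolated)
Conditions: BCl3 (1 M in CH2Cl2, 1.5 equiv), CH2Cl2, −78 → 0 °C; then H2O
Reagents that add atoms: none
Why: In this chelation-controlled Lewis-acid ether cleavage, BCl3 should bind between the lactone carbonyl and the peri methoxy oxygen so that chloride removes only that methyl group, leaving the 6-methoxy group, the enol lactone and the acetate intact at low temperature.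

**Step 8**
Reactants: 18 11-(8-hydroxy-6-methoxy-1-oxo-1H-isochromen-3-yl)undecyl acetate
Product: 19 2-hydroxy-6-(13-hydroxy-2-oxotridecyl)-4-methoxybenzoic acid
Conditions: LiOH (5 equiv), THF/H2O (3:1, no alcohol cosolvent), rt; then 1 M HCl to pH 3, 0 °C
Reagents that add atoms: lithium hydroxide (aqueous; its oxygen becomes one carboxyl oxygen), [Li+].[OH-]
Why: In this saponification, hydroxide should cleave the primary acetate and add to the enol-lactone carbonyl with expulsion of the C2' ketone enolate, and cold, mild acidification of the carboxylate should give the keto acid without acid-catalysed re-closure.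

**Compound list**
1 | 3,5-dimethoxyphenol | COc1cc(O)cc(OC)c1 | starting material
2 | 3,5-dimethoxyphenyl isopropylcarbamate | COc1cc(OC)cc(OC(=O)NC(C)C)c1 | intermediate
3 | 3,5-dimethoxyphenyl N-(tert-butyldimethylsilyl)-N-isopropylcarbamate (not isolated) | COc1cc(OC)cc(OC(=O)N(C(C)C)[Si](C)(C)C(C)(C)C)c1 | intermediate
4 | [2-({[tert-butyldimethylsilyl](isopropyl)carbamoyl}oxy)-4,6-dimethoxyphenyl]lithium (not isolated) | [Li]c1c(OC)cc(OC)cc1OC(=O)N(C(C)C)[Si](C)(C)C(C)(C)C | intermediate
5 | 3,5-dimethoxy-2-(trimethylsilyl)phenyl N-(tert-butyldimethylsilyl)-N-isopropylcarbamate (not isolated) | COc1cc(OC)c([Si](C)(C)C)c(OC(=O)N(C(C)C)[Si](C)(C)C(C)(C)C)c1 | intermediate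
6 | 3,5-dimethoxy-2-(trimethylsilyl)phenyl isopropylcarbamate | COc1cc(OC)c([Si](C)(C)C)c(OC(=O)NC(C)C)c1 | intermediate
7 | 3,5-dimethoxy-2-(trimethylsilyl)phenol (not isolated) | COc1cc(OC)c([Si](C)(C)C)c(O)c1 | intermediate
8 | 3,5-dimethoxy-2-(trimethylsilyl)phenyl trifluoromethanesulfonate | COc1cc(OC)c([Si](C)(C)C)c(OS(=O)(=O)C(F)(F)F)c1 | intermediate
9 | 11-bromoundecan-1-ol | OCCCCCCCCCCCBr | starting material
10 | lithium acetylide ethylenediamine complex | [Li]C#C.NCCN | starting material
11 | tridec-12-yn-1-ol | C#CCCCCCCCCCCCO | intermediate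
12 | tridec-12-yn-1-yl acetate | C#CCCCCCCCCCCCOC(C)=O | intermediate
13 | carbon dioxide | O=C=O | starting material
14 | 3,5-dimethoxybenzyne (1,2-didehydro-3,5-dimethoxybenzene; not isolated) | COC1=CC(OC)=CC#C1 | intermediate
15 | cesium 2-(13-acetoxytridec-1-yn-1-yl)-4,6-dimethoxybenzoate (not isolated) | COc1cc(OC)c(C(=O)[O-])c(C#CCCCCCCCCCCCOC(C)=O)c1.[Cs+] | intermediate
16 | 11-(6,8-dimethoxy-1-oxo-1H-isochromen-3-yl)undecyl acetate | COc1cc(OC)c2c(c1)C=C(CCCCCCCCCCCOC(C)=O)OC2=O | intermediate
17 | 11-{8-[(dichloroboranyl)oxy]-6-methoxy-1-oxo-1H-isochromen-3-yl}undecyl acetate (not isolated) | COc1cc(OB(Cl)Cl)c2c(c1)C=C(CCCCCCCCCCCOC(C)=O)OC2=O | intermediate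
18 | 11-(8-hydroxy-6-methoxy-1-oxo-1H-isochromen-3-yl)undecyl acetate | COc1cc(O)c2c(c1)C=C(CCCCCCCCCCCOC(C)=O)OC2=O | intermediate
19 | 2-hydroxy-6-(13-hydroxy-2-oxotridecyl)-4-methoxybenzoic acid | COc1cc(O)c(C(=O)O)c(CC(=O)CCCCCCCCCCCO)c1 | target

Total step count: 8. Longest linear sequence: 6 steps (steps 1, 2, 3, 6, 7, 8); the alkyne branch (steps 4, 5) joins at step 6.

**Steps most likely to fail**

1. Step 6. The aryne may be consumed by simple hydroalkynylation without CO2 capture or by decomposition before the copper acetylide intercepts it, and the carboxylate may close in the 5-exo mode to an alkylidene phthalide. Fallback: the same two ring positions are functionalised one at a time. Setting out from carbamate 2, the aryllithium 4 is generated as in step 2 and quenched with methyl chloroformate in place of TMSCl. This gives methyl 2-({[tert-butyldimethylsilyl](isopropyl)carbamoyl}oxy)-4,6-dimethoxybenzoate F1, whose N–Si bond is hydrolysed on NaHSO4 work-up to methyl 2-[(isopropylcarbamoyl)oxy]-4,6-dimethoxybenzoate F2. DBU/Et2NH in MeCN should release methyl 2-hydroxy-4,6-dimethoxybenzoate F3, which is triflated in the same flask with PhNTf2 to methyl 2,4-dimethoxy-6-{[(trifluoromethyl)sulfonyl]oxy}benzoate F4. Sonogashira coupling of this triflate with alkyne 12 (PdCl2(PPh3)2, CuI, Et3N, DMF, 70 °C) should give methyl 2-(13-acetoxytridec-1-yn-1-yl)-4,6-dimethoxybenzoate F5. Electrophilic 6-endo-dig lactonisation of the ester with catalytic AuCl3 in wet MeCN, with loss of methanol, brings the sequence back to the route at isocoumarin 16.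

2. Step 2. Incomplete N-silylation would allow anionic migration of the carbamoyl group onto the ring, and competing deprotonation between the two methoxy groups would place silicon at the wrong carbon. Fallback: the silyl group is delivered by halogen–metal exchange and O-to-C silyl migration instead of directed deprotonation. Setting out from phenol 1, bromination with NBS in CH2Cl2 at −78 °C should give 2-bromo-3,5-dimethoxyphenol F6, with any para-bromo isomer removed by chromatography. Silylation with hexamethyldisilazane in refluxing THF gives (2-bromo-3,5-dimethoxyphenoxy)trimethylsilane F7. Treatment with n-BuLi in THF at −78 °C forms [2,4-dimethoxy-6-(trimethylsilyloxy)phenyl]lithium F8, which should undergo retro-Brook rearrangement to the lithium salt of phenol 7. Quenching with Tf2O in the same flask comes back to the route at triflate 8.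

3. Step 8. Deprotonation of the C8 phenol turns the lactone into a phenoxide-deactivated salicylate, so ring opening may stall; forcing it, or the acidification afterwards, invites decarboxylation or re-closure of the ring. Fallback: the phenol is masked while the lactone is opened and is uncovered last under neutral conditions. Setting out from 18, benzylation (BnBr, K2CO3, DMF, 50 °C) should give 11-[8-(benzyloxy)-6-methoxy-1-oxo-1H-isochromen-3-yl]undecyl acetate F9. LiOH in THF/H2O then cleaves the acetate and opens the now unhindered enol lactone to 2-(benzyloxy)-6-(13-hydroxy-2-oxotridecyl)-4-methoxybenzoic acid F10 after mild acidification. Hydrogenolysis (H2, 10 % Pd/C, EtOAc, rt) removes the benzyl group and comes back to the route at target 19.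

**Further compounds**
F1 | step 6 | methyl 2-({[tert-butyldimethylsilyl](isopropyl)carbamoyl}oxy)-4,6-dimethoxybenzoate | COC(=O)c1c(OC)cc(OC)cc1OC(=O)N(C(C)C)[Si](C)(C)C(C)(C)C
F2 | step 6 | methyl 2-[(isopropylcarbamoyl)oxy]-4,6-dimethoxybenzoate | COC(=O)c1c(OC)cc(OC)cc1OC(=O)NC(C)C
F3 | step 6 | methyl 2-hydroxy-4,6-dimethoxybenzoate | COC(=O)c1c(O)cc(OC)cc1OC
F4 | step 6 | methyl 2,4-dimethoxy-6-{[(trifluoromethyl)sulfonyl]oxy}benzoate | COC(=O)c1c(OC)cc(OC)cc1OS(=O)(=O)C(F)(F)F
F5 | step 6 | methyl 2-(13-acetoxytridec-1-yn-1-yl)-4,6-dimethoxybenzoate | COC(=O)c1c(OC)cc(OC)cc1C#CCCCCCCCCCCCOC(C)=O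
F6 | step 2 | 2-bromo-3,5-dimethoxyphenol | COc1cc(O)c(Br)c(OC)c1
F7 | step 2 | (2-bromo-3,5-dimethoxyphenoxy)trimethylsilane | COc1cc(O[Si](C)(C)C)c(Br)c(OC)c1
F8 | step 2 | [2,4-dimethoxy-6-(trimethylsilyloxy)phenyl]lithium | [Li]c1c(OC)cc(OC)cc1O[Si](C)(C)C
F9 | step 8 | 11-[8-(benzyloxy)-6-methoxy-1-oxo-1H-isochromen-3-yl]undecyl acetate | COc1cc(OCc3ccccc3)c2c(c1)C=C(CCCCCCCCCCCOC(C)=O)OC2=O
F10 | step 8 | 2-(benzyloxy)-6-(13-hydroxy-2-oxotridecyl)-4-methoxybenzoic acid | COc1cc(OCc2ccccc2)c(C(=O)O)c(CC(=O)CCCCCCCCCCCO)c1
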